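Numbering: ring O1, C2, C3, C4, C5. Syringyl groups sit on C2 and C5, CH2OH carbons C3a on C3 and C4a on C4, and all four substituents lie on one face (meso).
Enabling feature: C2 is benzylic, bound to O1 and 1,5 to C3. The ring is therefore cut at C2–C3, where a carbenoid at C3 inserts into a C–H bond of an ArCH2–O1 ether carried by C5.
Further cuts: O1–C2 (benzylic etherification of the C5 hydroxyl) and C4–C5 (anti aldol of a succinyl imide with the aryl aldehyde). Both aryl units come from syringaldehyde.
Forward order: C4–C5, then O1–C2, then a γ-lactone C3a(=O)–O–C4a that ties the two arms together, then diazo transfer at C3. The tetrahydrofuran ring closes last by C2–C3 insertion, and LiAlH4 and hydrogenolysis finish.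
Stereochemistry: C4/C5 come from the anti aldol, C3 from the compulsory cis fusion of the new ring to the lactone, and C2 from endo, 2,5-cis insertion. No stereocentre is touched afterwards.

Key step: step 9

Remark: the target is meso, so every chiral intermediate is made as a racemate. Descriptors marked * and the SMILES strings show the relative configuration through one enantiomer. Ar = 4-(benzyloxy)-3,5-dimethoxyphenyl.

Step 1
Reactants: 1 syringaldehyde; 2 benzyl bromide
Product: 3 4-(benzyloxy)-3,5-dimethoxybenzaldehyde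
Conditions: K2CO3, DMF, 60 °C
Reagents that add atoms: none
Why: Williamson ether synthesis, in which carbonate deprotonates the acidic, aldehyde-conjugated phenol and the phenoxide displaces bromide from the benzylic halide while the aldehyde stays inert.

Step 2
Reactants: 3 4-(benzyloxy)-3,5-dimethoxybenzaldehyde (one portion)
Product: 4 [4-(benzyloxy)-3,5-dimethoxyphenyl]methanol
Conditions: NaBH4, MeOH, 0 °C
Reagents that add atoms: none
Why: Borohydride reduction of an aromatic aldehyde to the benzylic alcohol is fast at 0 °C and leaves the aryl ethers untouched.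

Step 3
Reactants: 4 [4-(benzyloxy)-3,5-dimethoxyphenyl]methanol
Product: 5 [4-(benzyloxy)-3,5-dimethoxyphenyl]methyl 2,2,2-trichloroacetimidate
Conditions: Cl3CCN, DBU (10 mol %), CH2Cl2, 0 °C
Reagents that add atoms: trichloroacetonitrile, N#CC(Cl)(Cl)Cl
Why: Base-catalysed addition of the primary alcohol to the electron-poor nitrile (trichloroacetimidate formation) is the standard way to turn an electron-rich benzylic alcohol into an alkylating agent that works without base.

Step 4
Reactants: 6 1,3-oxazolidin-2-one; 7 4-tert-butoxy-4-oxobutanoic acid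
Product: 8 tert-butyl 4-oxo-4-(2-oxo-1,3-oxazolidin-3-yl)butanoate
Conditions: DCC, DMAP (10 mol %), CH2Cl2, 0 °C to rt
Reagents that add atoms: none
Why: Steglich-type carbodiimide coupling, in which DMAP passes the activated acyl group to the weakly nucleophilic carbamate nitrogen, gives the imide and leaves C3a masked as a tert-butyl ester, so that C4a and C3a stay differentiated.

Step 5
Reactants: 3 4-(benzyloxy)-3,5-dimethoxybenzaldehyde; 8 tert-butyl 4-oxo-4-(2-oxo-1,3-oxazolidin-3-yl)butanoate
Product: 10 tert-butyl (3S*,4R*)-4-Ar-4-hydroxy-3-(2-oxo-1,3-oxazolidine-3-carbonyl)butanoate (anti aldol adduct), via trimethylsilyl ether 9 (not isolated)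
Conditions: MgCl2 (20 mol %), Et3N, Me3SiCl, EtOAc, rt; then CF3CO2H (cat.), MeOH, rt
Reagents that add atoms: chlorotrimethylsilane, C[Si](C)(C)Cl (its Me3Si group is held by 9 only)
Why: Magnesium halide-catalysed direct aldol addition of an N-acyl oxazolidinone, in which soft enolisation occurs only next to the chelating imide (at C4), O-silylation makes the reversible addition to the non-enolisable aromatic aldehyde irreversible, the anti preference typical of this reaction type with aromatic aldehydes sets C4 and C5 in the relative configuration that later places C4a and the C5 aryl group cis on the ring, and the bulky tert-butyl ester resists lactonisation by the aldolate.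

Step 6
Reactants: 10 anti aldol adduct; 5 [4-(benzyloxy)-3,5-dimethoxyphenyl]methyl 2,2,2-trichloroacetimidate
Product: 11 tert-butyl (3S*,4R*)-4-Ar-4-(Ar-methoxy)-3-(2-oxo-1,3-oxazolidine-3-carbonyl)butanoate
Conditions: CF3SO3H (2 mol %), CH2Cl2–cyclohexane, 0 °C
Reagents that add atoms: none
Why: Acid-catalysed O-alkylation with a benzylic trichloroacetimidate lets the C5 hydroxyl capture an electron-rich benzylic cation equivalent without any base, so retro-aldol cleavage and epimerisation at C4 are avoided and the C5–O bond is never broken.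

Step 7
Reactants: 11 tert-butyl (3S*,4R*)-4-Ar-4-(Ar-methoxy)-3-(2-oxo-1,3-oxazolidine-3-carbonyl)butanoate
Product: 13 (4R*)-4-[(R*)-Ar(Ar-methoxy)methyl]oxolan-2-one, via hydroxy ester 12 (not isolated)
Conditions: LiBH4, MeOH (1 equiv.), THF, 0 °C; aqueous work-up; then camphorsulfonic acid (10 mol %), CH2Cl2, rt
Reagents that add atoms: none
Why: Reductive cleavage of an N-acyl oxazolidinone followed by lactonisation, in which LiBH4 attacks the lithium-chelated exocyclic imide carbonyl far faster than the tert-butyl ester and the freed C4a hydroxyl then displaces tert-butanol from C3a in an acid-catalysed 5-exo-trig acyl substitution, under an acid no stronger than the one the dibenzylic ether already withstood and without touching C4 or C5.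

Step 8
Reactants: 13 (4R*)-4-[(R*)-Ar(Ar-methoxy)methyl]oxolan-2-one
Product: 15 (4R*)-3-diazo-4-[(R*)-Ar(Ar-methoxy)methyl]oxolan-2-one, via trifluoroacetyl lactone 14 (not isolated)
Conditions: LiN(SiMe3)2, THF, −78 °C; CF3CO2CH2CF3, −78 °C; aq. HCl work-up; then 4-acetamidobenzenesulfonyl azide, Et3N, MeCN, rt
Reagents that add atoms: 2,2,2-trifluoroethyl trifluoroacetate, O=C(OCC(F)(F)F)C(F)(F)F (its CF3CO group is held by 14 only); 4-acetamidobenzenesulfonyl azide, CC(=O)Nc1ccc(cc1)S(=O)(=O)N=[N+]=[N-] (source of the N2 unit of 15)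
Why: Regitz-type deacylative diazo transfer, in which the lactone enolate is C-trifluoroacetylated at C3 and the resulting 1,3-dicarbonyl compound takes N2 from the sulfonyl azide with loss of the trifluoroacetyl group as its N-sulfonyl amide, is established for ketones, esters and lactones that do not undergo direct transfer, and C4 is not acidic and keeps its configuration.

Step 9
Reactants: 15 (4R*)-3-diazo-4-[(R*)-Ar(Ar-methoxy)methyl]oxolan-2-one
Product: 16 (3aR*,4R*,6S*,6aR*)-4,6-di-Ar-tetrahydro-1H,3H-furo[3,4-c]furan-1-one (cis-fused; both aryl groups endo, that is cis to the lactone ring)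
Conditions: Rh2(O2CCMe3)4 (1 mol %), CH2Cl2, 4 Å MS, 0 °C, slow addition of 15
Reagents that add atoms: none
Why: Rh2(O2CCMe3)4 expels N2 from 15, and the electrophilic rhodium carbenoid at C3 takes up a C2–H bond in a concerted, asynchronous three-centre process in which the positive charge building at C2 is carried by the O1 lone pair and the alkoxy-substituted aryl ring while C2–C3 forms as the metal departs. The closest known reaction type is the intramolecular 1,5 C–H insertion of α-diazo-γ-butyrolactones and α-diazo esters into benzylic ether C–H bonds, which gives furofuranones and tetrahydrofuran-3-carboxylates. The tetrahydrofuran ring O1–C2–C3–C4–C5 closes by this 1,5-insertion (C2–C3 bond, five-membered envelope-like array with O1 as the flap) and is annulated to the existing lactone. C3 is controlled by the lactone tether, because two fused five-membered rings can only be cis-fused, so C2 adds to the carbenoid face that carries C5 and C3a ends cis to C4a. C2 is controlled by the choice between its two diastereotopic hydrogens: the array that keeps the C2 aryl group pseudo-equatorial, endo and turned away from the pivalate wall of the catalyst also sets it cis to the C5 aryl group, in line with the endo preference known for such diazolactone insertions. The step needs insertion to outrun the 1,2-shift of the C4 hydrogen, attack on the electron-rich C5 aryl ring and carbene dimerisation, and this is secured by the doubly activated C2–H bond, the few free rotors left by the tether, the bulky electron-rich carboxylate ligands, the low temperature and the slow addition.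

Step 10
Reactants: 16 (3aR*,4R*,6S*,6aR*)-4,6-di-Ar-tetrahydro-1H,3H-furo[3,4-c]furan-1-one
Product: 17 [(2R,3R,4S,5S)-2,5-di-Ar-oxolane-3,4-diyl]dimethanol (all-cis, meso)
Conditions: LiAlH4, THF, 0 °C; then H2O, aq. NaOH
Reagents that add atoms: none
Why: Lactone reduction with LiAlH4 opens the C3a–O bond and frees both primary alcohols at once, and hydride addition is faster than enolisation, so the crowded all-cis arrangement at C3 is kept.

Step 11
Reactants: 17 [(2R,3R,4S,5S)-2,5-di-Ar-oxolane-3,4-diyl]dimethanol
Product: 18 [(2R,3R,4S,5S)-2,5-bis(4-hydroxy-3,5-dimethoxyphenyl)oxolane-3,4-diyl]dimethanol (all-cis, meso; target)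
Conditions: H2 (1 atm), 10% Pd/C, EtOAc–MeOH, rt, stopped after uptake of 2 equiv. of H2
Reagents that add atoms: none
Why: Catalytic hydrogenolysis cleaves aryl benzyl ethers far faster than the two secondary benzylic C–O bonds of the ring, as is common practice with 2,5-diaryl tetrahydrofuran lignans, and the neutral medium avoids quinone-methide epimerisation at C2 and C5.

Compound list
1 | syringaldehyde (4-hydroxy-3,5-dimethoxybenzaldehyde) | COc1cc(C=O)cc(OC)c1O | starting material
2 | benzyl bromide | BrCc1ccccc1 | starting material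
3 | 4-(benzyloxy)-3,5-dimethoxybenzaldehyde | COc1cc(C=O)cc(OC)c1OCc1ccccc1 | intermediate
4 | [4-(benzyloxy)-3,5-dimethoxyphenyl]methanol | COc1cc(CO)cc(OC)c1OCc1ccccc1 | intermediate
5 | [4-(benzyloxy)-3,5-dimethoxyphenyl]methyl 2,2,2-trichloroacetimidate | COc1cc(COC(=N)C(Cl)(Cl)Cl)cc(OC)c1OCc1ccccc1 | intermediate
6 | 1,3-oxazolidin-2-one | O=C1NCCO1 | starting material
7 | 4-tert-butoxy-4-oxobutanoic acid (mono-tert-butyl succinate) | CC(C)(C)OC(=O)CCC(=O)O | starting material
8 | tert-butyl 4-oxo-4-(2-oxo-1,3-oxazolidin-3-yl)butanoate | CC(C)(C)OC(=O)CCC(=O)N1CCOC1=O | intermediate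
9 | tert-butyl (3S*,4R*)-4-[4-(benzyloxy)-3,5-dimethoxyphenyl]-3-(2-oxo-1,3-oxazolidine-3-carbonyl)-4-(trimethylsilyloxy)butanoate (anti, racemic) | CC(C)(C)OC(=O)C[C@H](C(=O)N1CCOC1=O)[C@@H](O[Si](C)(C)C)c1cc(OC)c(OCc2ccccc2)c(OC)c1 | intermediate
10 | tert-butyl (3S*,4R*)-4-[4-(benzyloxy)-3,5-dimethoxyphenyl]-4-hydroxy-3-(2-oxo-1,3-oxazolidine-3-carbonyl)butanoate (anti, racemic) | CC(C)(C)OC(=O)C[C@H](C(=O)N1CCOC1=O)[C@@H](O)c1cc(OC)c(OCc2ccccc2)c(OC)c1 | intermediate
11 | tert-butyl (3S*,4R*)-4-[4-(benzyloxy)-3,5-dimethoxyphenyl]-4-{[4-(benzyloxy)-3,5-dimethoxyphenyl]methoxy}-3-(2-oxo-1,3-oxazolidine-3-carbonyl)butanoate (racemic) | CC(C)(C)OC(=O)C[C@H](C(=O)N1CCOC1=O)[C@@H](OCc1cc(OC)c(OCc2ccccc2)c(OC)c1)c1cc(OC)c(OCc2ccccc2)c(OC)c1 | intermediate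
12 | tert-butyl (3R*,4R*)-4-[4-(benzyloxy)-3,5-dimethoxyphenyl]-4-{[4-(benzyloxy)-3,5-dimethoxyphenyl]methoxy}-3-(hydroxymethyl)butanoate (racemic) | CC(C)(C)OC(=O)C[C@H](CO)[C@@H](OCc1cc(OC)c(OCc2ccccc2)c(OC)c1)c1cc(OC)c(OCc2ccccc2)c(OC)c1 | intermediate
13 | (4R*)-4-{(R*)-[4-(benzyloxy)-3,5-dimethoxyphenyl]{[4-(benzyloxy)-3,5-dimethoxyphenyl]methoxy}methyl}oxolan-2-one (racemic) | O=C1OC[C@H]([C@@H](OCc2cc(OC)c(OCc3ccccc3)c(OC)c2)c2cc(OC)c(OCc3ccccc3)c(OC)c2)C1 | intermediate
14 | 3-(trifluoroacetyl) derivative of 13 (C3 unassigned, largely enolised; racemic) | O=C1OC[C@H]([C@@H](OCc2cc(OC)c(OCc3ccccc3)c(OC)c2)c2cc(OC)c(OCc3ccccc3)c(OC)c2)C1C(=O)C(F)(F)F | intermediate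
15 | (4R*)-3-diazo-4-{(R*)-[4-(benzyloxy)-3,5-dimethoxyphenyl]{[4-(benzyloxy)-3,5-dimethoxyphenyl]methoxy}methyl}oxolan-2-one (racemic; precursor of the key step) | O=C1OC[C@H]([C@@H](OCc2cc(OC)c(OCc3ccccc3)c(OC)c2)c2cc(OC)c(OCc3ccccc3)c(OC)c2)C1=[N+]=[N-] | intermediate
16 | (3aR*,4R*,6S*,6aR*)-4,6-bis[4-(benzyloxy)-3,5-dimethoxyphenyl]tetrahydro-1H,3H-furo[3,4-c]furan-1-one (cis-fused, both aryl groups endo; racemic; product of the key step) | O=C1OC[C@H]2[C@@H]1[C@@H](c1cc(OC)c(OCc3ccccc3)c(OC)c1)O[C@H]2c1cc(OC)c(OCc2ccccc2)c(OC)c1 | intermediate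
17 | [(2R,3R,4S,5S)-2,5-bis[4-(benzyloxy)-3,5-dimethoxyphenyl]oxolane-3,4-diyl]dimethanol (all-cis, meso) | COc1cc([C@H]2O[C@@H](c3cc(OC)c(OCc4ccccc4)c(OC)c3)[C@@H](CO)[C@H]2CO)cc(OC)c1OCc1ccccc1 | intermediate
18 | [(2R,3R,4S,5S)-2,5-bis(4-hydroxy-3,5-dimethoxyphenyl)oxolane-3,4-diyl]dimethanol (all-cis, meso) | COc1cc([C@H]2O[C@@H](c3cc(OC)c(O)c(OC)c3)[C@@H](CO)[C@H]2CO)cc(OC)c1O | target

Total step count: 11 steps.
Longest linear sequence: 9 steps (steps 1, 2, 3, 6, 7, 8, 9, 10, 11, from syringaldehyde).

Steps most likely to fail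

1. Step 9.
- What may go wrong: migration of the C4 hydrogen to the carbenoid carbon, electrophilic attack of the carbenoid on the nucleophilic ortho position of the C5 aryl ring, or insertion into the other C2–H bond with loss of 2,5-cis control.
- Fallback: the carbenoid is given up, and all four stereocentres are set at once by syn hydrogenation of a furan.
- The fallback sets out from 3. Roskamp homologation (ethyl diazoacetate, SnCl2, CH2Cl2, rt) should give ethyl 3-Ar-3-oxopropanoate F1.
- Oxidative enolate dimerisation (NaH, then I2, THF) should give diethyl 2,3-bis(Ar-carbonyl)butanedioate F2.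
- Paal–Knorr cyclodehydration (TsOH, toluene, reflux) should give diethyl 2,5-di-Ar-furan-3,4-dicarboxylate F3.
- Hydrogenation over Pd/C under pressure (EtOAc–AcOH) should add hydrogen to one face of the furan and remove both benzyl groups, giving diethyl all-cis-2,5-bis(4-hydroxy-3,5-dimethoxyphenyl)oxolane-3,4-dicarboxylate F4.
- LiAlH4 in THF at 0 °C then comes back to the route at 18.

2. Step 6.
- What may go wrong: slow capture by the hindered C5 hydroxyl, so that the imidate is lost through rearrangement to the N-benzyl amide or through Friedel–Crafts self-alkylation. Acid-induced ionisation of the C5–O bond could also scramble C5.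
- Fallback: the O1–C2 bond is made by reductive etherification instead of alkylation.
- The fallback sets out from silyl ether 9, which is then not methanolysed but taken on after filtration, and from a second portion of aldehyde 3.
- Me3SiOSO2CF3 (cat.) and Et3SiH in CH2Cl2 at −78 °C should condense the two to the oxocarbenium ion between the aldehyde carbon and the C5 oxygen and reduce it.
- This comes back to the route at 11, makes steps 2 and 3 superfluous and creates no compound outside the list (F0).

3. Step 5.
- What may go wrong: erosion of the anti preference because the ester arm competes with the imide for magnesium, and reversal of the addition before silylation.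
- Fallback: the closed, silylation-driven aldol is replaced by the open-transition-state addition of a chlorotitanium enolate to an oxocarbenium ion. This reaction type is anti-selective and delivers the O1–C2 ether in the same operation.
- The fallback sets out from 3 (with 4 and 7). Acetalisation of 3 with two equivalents of 4 (pyridinium tosylate, benzene, azeotropic removal of water) should give 4-(benzyloxy)-3,5-dimethoxybenzaldehyde bis(Ar-methyl) acetal F5.
- Coupling of 7 with 1,3-thiazolidine-2-thione (DCC, DMAP) should give tert-butyl 4-oxo-4-(2-thioxo-1,3-thiazolidin-3-yl)butanoate F6.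
- Enolisation of F6 (TiCl4, iPr2NEt, CH2Cl2, −78 °C) and addition of F5 with BF3·OEt2 should give tert-butyl (3S*,4R*)-4-Ar-4-(Ar-methoxy)-3-(2-thioxo-1,3-thiazolidine-3-carbonyl)butanoate F7.
- NaBH4 in THF–EtOH removes the thiazolidinethione and comes back to the route at 12.

Further compounds
F1 | step 9 | ethyl 3-[4-(benzyloxy)-3,5-dimethoxyphenyl]-3-oxopropanoate | CCOC(=O)CC(=O)c1cc(OC)c(OCc2ccccc2)c(OC)c1
F2 | step 9 | diethyl 2,3-bis[4-(benzyloxy)-3,5-dimethoxybenzoyl]butanedioate (mixture of diastereomers) | CCOC(=O)C(C(=O)c1cc(OC)c(OCc2ccccc2)c(OC)c1)C(C(=O)OCC)C(=O)c1cc(OC)c(OCc2ccccc2)c(OC)c1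
F3 | step 9 | diethyl 2,5-bis[4-(benzyloxy)-3,5-dimethoxyphenyl]furan-3,4-dicarboxylate | CCOC(=O)c1c(-c2cc(OC)c(OCc3ccccc3)c(OC)c2)oc(-c2cc(OC)c(OCc3ccccc3)c(OC)c2)c1C(=O)OCC
F4 | step 9 | diethyl all-cis-2,5-bis(4-hydroxy-3,5-dimethoxyphenyl)oxolane-3,4-dicarboxylate (meso) | COc1cc([C@H]2O[C@@H](c3cc(OC)c(O)c(OC)c3)[C@@H](C(=O)OCC)[C@H]2C(=O)OCC)cc(OC)c1O
F0 | step 6 | none | none
F5 | step 5 | 4-(benzyloxy)-3,5-dimethoxybenzaldehyde bis{[4-(benzyloxy)-3,5-dimethoxyphenyl]methyl} acetal | COc1cc(C(OCc2cc(OC)c(OCc3ccccc3)c(OC)c2)OCc2cc(OC)c(OCc3ccccc3)c(OC)c2)cc(OC)c1OCc1ccccc1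
F6 | step 5 | tert-butyl 4-oxo-4-(2-thioxo-1,3-thiazolidin-3-yl)butanoate | CC(C)(C)OC(=O)CCC(=O)N1CCSC1=S
F7 | step 5 | tert-butyl (3S*,4R*)-4-[4-(benzyloxy)-3,5-dimethoxyphenyl]-4-{[4-(benzyloxy)-3,5-dimethoxyphenyl]methoxy}-3-(2-thioxo-1,3-thiazolidine-3-carbonyl)butanoate (racemic) | CC(C)(C)OC(=O)C[C@H](C(=O)N1CCSC1=S)[C@@H](OCc1cc(OC)c(OCc2ccccc2)c(OC)c1)c1cc(OC)c(OCc2ccccc2)c(OC)c1
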